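Agecorynin E is a (2S)-flavanone in which O1 of ring C bridges the sp3 carbinol carbon C2 and the aryl carbon C8a of ring A. Everything rests on cutting O1–C8a. An intramolecular copper-catalysed aryl ether synthesis joins an already (S)-configured C2 hydroxyl to a C8a bromide and closes ring C in one operation. The C2–O bond, and hence the stereocentre, is left untouched. The precursor is the open-chain syn bromo diol 9, with C4 held as an alcohol so that no β-hydroxy ketone meets hot base. C2 is set beforehand by enantioselective conjugate borylation of a chalcone. C4 oxidation and neutral debenzylation finish the route.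

Key step: step 5

Assumption: the hand of the ferrocenyl diphosphine that leads to the (S)-boronate is assigned by analogy with other β-aryl enones; it is to be checked on 7 (chiral HPLC, MTPA esters), and the mirror-image ligand, equally available, is used should the check demand it.

Step 1
Reactants: 1 5-bromo-1,2,3-trimethoxybenzene; 2 acetyl chloride
Product: 3 1-(6-bromo-2,3,4-trimethoxyphenyl)ethan-1-one
Conditions: SnCl4 (1.2 equiv), CH2Cl2, −10 °C to 0 °C
Reagents that add atoms: none
Why: Friedel–Crafts acylation in which the two open ring positions of 1 are equivalent and each lies ortho and para to a methoxy group, so only one ketone can form, while SnCl4 at low temperature is preferred to AlCl3 to avoid chelation-driven loss of the methyl ether next to the new carbonyl.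

Step 2
Reactants: 3 1-(6-bromo-2,3,4-trimethoxyphenyl)ethan-1-one; 4 O-benzylvanillin (4-benzyloxy-3-methoxybenzaldehyde)
Product: 5 (E)-3-[4-(benzyloxy)-3-methoxyphenyl]-1-(6-bromo-2,3,4-trimethoxyphenyl)prop-2-en-1-one
Conditions: KOH, EtOH, rt
Reagents that add atoms: none
Why: Claisen–Schmidt condensation between a ketone with a single enolisable site and an aldehyde that cannot enolise, with E1cB loss of water giving the conjugated E-enone, and with the aryl bromide and all ethers inert to ethanolic hydroxide.

Step 3
Reactants: 5 (E)-3-[4-(benzyloxy)-3-methoxyphenyl]-1-(6-bromo-2,3,4-trimethoxyphenyl)prop-2-en-1-one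
Product: 7 (3S)-3-[4-(benzyloxy)-3-methoxyphenyl]-1-(6-bromo-2,3,4-trimethoxyphenyl)-3-hydroxypropan-1-one, via (S)-β-boryl ketone 6 (not isolated)
Conditions: CuCl (3 mol%), NaOtBu (6 mol%), (R)-1-[(S)-2-(diphenylphosphino)ferrocenyl]ethyldicyclohexylphosphine (3 mol%), B2pin2, MeOH (2 equiv), THF, rt; then NaBO3·4H2O, THF–H2O, 0 °C to rt
Reagents that add atoms: bis(pinacolato)diboron, CC1(C)OB(OC1(C)C)B1OC(C)(C)C(C)(C)O1 (Bpin group of 6); sodium perborate, [Na+].[Na+].O[B-]1(O)OO[B-](O)(O)OO1 (hydroxyl oxygen of 7)
Why: Enantioselective copper-catalysed conjugate borylation of a β-aryl enone followed by stereoretentive C–B oxidation, preferred to a methyl ketone boron aldol because reagent control in such acetate-type aldols is usually modest: the diphosphine-bound Cu–Bpin adds to one face of the enone β-carbon (future C2), methanol protonates the enolate and turns the catalyst over, and perborate swaps boron for oxygen with retention, so the ligand alone fixes the S configuration.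

Step 4
Reactants: 7 (3S)-3-[4-(benzyloxy)-3-methoxyphenyl]-1-(6-bromo-2,3,4-trimethoxyphenyl)-3-hydroxypropan-1-one
Product: 9 (1S,3R)-1-[4-(benzyloxy)-3-methoxyphenyl]-3-(6-bromo-2,3,4-trimethoxyphenyl)propane-1,3-diol, via diethylborinate chelate 8 (not isolated)
Conditions: Et2BOMe, THF–MeOH (4:1), −78 °C; NaBH4, −78 °C to −40 °C; then repeated evaporation from MeOH (no acid)
Reagents that add atoms: diethylmethoxyborane, CCB(CC)OC (Et2B group of 8)
Why: Narasaka–Prasad reduction in which boron ties the carbinol oxygen and the ketone oxygen into a six-membered chelate with ring B equatorial, and external hydride adds axially to give the 1,3-syn diol, so the existing S centre sets the new carbinol as R, while the acid-free work-up protects both electron-rich benzylic alcohols from ionisation.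

Step 5
Reactants: 9 (1S,3R)-1-[4-(benzyloxy)-3-methoxyphenyl]-3-(6-bromo-2,3,4-trimethoxyphenyl)propane-1,3-diol
Product: 10 (2S,4R)-2-[4-(benzyloxy)-3-methoxyphenyl]-5,6,7-trimethoxy-3,4-dihydro-2H-chromen-4-ol
Conditions: CuI (10 mol%), 3,4,7,8-tetramethyl-1,10-phenanthroline (20 mol%), Cs2CO3 (2 equiv), degassed toluene (0.02 M), 110 °C, under argon
Reagents that add atoms: none
Why: Cs2CO3 turns the hydroxyl on the ring B carbinol (future C2) into an alkoxide that binds ligated monovalent copper; oxidative addition of the C8a–Br bond then gives a trivalent aryl copper alkoxide held in a seven-membered cupracycle, and C–O reductive elimination releases 10 and regenerates monovalent copper. The closest known reaction type is the Ullmann-type intramolecular O-arylation of secondary alcohols by aryl bromides, an established entry to chromans and 2-arylchromans that also tolerates a second free hydroxyl. Ring C closes as a six-membered ring by ipso substitution at C8a, formally 6-exo-trig because the breaking C–Br bond lies outside the new ring. No stereocentre is created, since neither carbinol C–O bond is broken, so 1S of 9 becomes 2S of 10 and the syn diol maps onto the 2,4-trans flavan-4-ol. The step needs chemoselectivity between two secondary benzylic hydroxyls, and ring size secures it, because the C4 oxygen could reach C8a only through a four-membered benzoxete, while high dilution holds back intermolecular etherification. The electron-rich tetramethylphenanthroline is chosen because the trimethoxy-substituted bromide is reluctant in oxidative addition, air is excluded so that the benzylic alkoxides are not dehydrogenated, and the 4'-oxygen stays benzylated so that no quinone methide can form under base.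

Step 6
Reactants: 10 (2S,4R)-2-[4-(benzyloxy)-3-methoxyphenyl]-5,6,7-trimethoxy-3,4-dihydro-2H-chromen-4-ol
Product: 11 (2S)-2-[4-(benzyloxy)-3-methoxyphenyl]-5,6,7-trimethoxy-2,3-dihydro-4H-chromen-4-one
Conditions: Dess–Martin periodinane, pyridine, CH2Cl2, 0 °C to rt
Reagents that add atoms: none
Why: Dess–Martin oxidation turns the secondary benzylic C4 alcohol into the aryl ketone at or below room temperature, pyridine takes up the acetic acid that could ionise the very electron-rich C4 carbinol, and the medium is too weakly basic to open ring C, so C2 is untouched while the C4 stereocentre is erased as planned.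

Step 7
Reactants: 11 (2S)-2-[4-(benzyloxy)-3-methoxyphenyl]-5,6,7-trimethoxy-2,3-dihydro-4H-chromen-4-one
Product: 12 Agecorynin E, (2S)-2-(4-hydroxy-3-methoxyphenyl)-5,6,7-trimethoxy-2,3-dihydro-4H-chromen-4-one
Conditions: H2 (1 atm), Pd/C (10 wt%), EtOAc, rt, stopped at full conversion
Reagents that add atoms: none
Why: Catalytic hydrogenolysis cleaves the primary O–CH2Ph bond much faster than it attacks the ring C2–O1 bond or the hindered, electron-rich C4 ketone, and the neutral, base-free medium avoids the retro-oxa-Michael ring opening by which a flavanone with a free 4'-hydroxyl racemises, so 2S is kept.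

Compound list
1 | 5-bromo-1,2,3-trimethoxybenzene | COc1cc(Br)cc(OC)c1OC | starting material
2 | acetyl chloride | CC(=O)Cl | starting material
3 | 1-(6-bromo-2,3,4-trimethoxyphenyl)ethan-1-one (same group as 2-bromo-4,5,6-trimethoxyphenyl; acetyl flanked by Br and OMe) | CC(=O)c1c(Br)cc(OC)c(OC)c1OC | intermediate
4 | O-benzylvanillin, 4-(benzyloxy)-3-methoxybenzaldehyde | COc1cc(C=O)ccc1OCc1ccccc1 | starting material
5 | (E)-3-[4-(benzyloxy)-3-methoxyphenyl]-1-(6-bromo-2,3,4-trimethoxyphenyl)prop-2-en-1-one | COc1cc(/C=C/C(=O)c2c(Br)cc(OC)c(OC)c2OC)ccc1OCc1ccccc1 | intermediate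
6 | (3S)-3-[4-(benzyloxy)-3-methoxyphenyl]-1-(6-bromo-2,3,4-trimethoxyphenyl)-3-(4,4,5,5-tetramethyl-1,3,2-dioxaborolan-2-yl)propan-1-one, not isolated | COc1cc([C@@H](B2OC(C)(C)C(C)(C)O2)CC(=O)c2c(Br)cc(OC)c(OC)c2OC)ccc1OCc1ccccc1 | intermediate
7 | (3S)-3-[4-(benzyloxy)-3-methoxyphenyl]-1-(6-bromo-2,3,4-trimethoxyphenyl)-3-hydroxypropan-1-one | COc1cc([C@@H](O)CC(=O)c2c(Br)cc(OC)c(OC)c2OC)ccc1OCc1ccccc1 | intermediate
8 | O-diethylboryl derivative of 7 (drawn open; the ketone oxygen coordinates to boron), not isolated | COc1cc([C@@H](OB(CC)CC)CC(=O)c2c(Br)cc(OC)c(OC)c2OC)ccc1OCc1ccccc1 | intermediate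
9 | (1S,3R)-1-[4-(benzyloxy)-3-methoxyphenyl]-3-(6-bromo-2,3,4-trimethoxyphenyl)propane-1,3-diol, syn diol | COc1cc([C@@H](O)C[C@@H](O)c2c(Br)cc(OC)c(OC)c2OC)ccc1OCc1ccccc1 | intermediate
10 | (2S,4R)-2-[4-(benzyloxy)-3-methoxyphenyl]-5,6,7-trimethoxy-3,4-dihydro-2H-chromen-4-ol, 2,4-trans flavan-4-ol | COc1cc([C@@H]2C[C@@H](O)c3c(cc(OC)c(OC)c3OC)O2)ccc1OCc1ccccc1 | intermediate
11 | (2S)-2-[4-(benzyloxy)-3-methoxyphenyl]-5,6,7-trimethoxy-2,3-dihydro-4H-chromen-4-one | COc1cc([C@@H]2CC(=O)c3c(cc(OC)c(OC)c3OC)O2)ccc1OCc1ccccc1 | intermediate
12 | Agecorynin E, (2S)-2-(4-hydroxy-3-methoxyphenyl)-5,6,7-trimethoxy-2,3-dihydro-4H-chromen-4-one | COc1cc([C@@H]2CC(=O)c3c(cc(OC)c(OC)c3OC)O2)ccc1O | target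

Total step count: 7. Longest linear sequence: 7 steps (from 1).

Steps most likely to fail

**Step 5.**
- What may go wrong: oxidative addition may be slow at the electron-rich, ortho-substituted bromide. That leaves room for hydrodebromination, dehydrogenation of a benzylic alkoxide or intermolecular etherification.
- Fallback: it sets out from 4 and returns at 11. It makes the other ring C ether bond, O1–C2, by Mitsunobu displacement with inversion.
  - Aldehyde 4 is condensed (KOH, EtOH) with purchased 1-(6-hydroxy-2,3,4-trimethoxyphenyl)ethan-1-one F1 to give the 2'-hydroxychalcone F2.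
  - Conjugate borylation as in step 3, but with the mirror-image ligand and with the hydrogen-bonded phenol tolerated as an extra proton source, gives the (R)-β-boryl ketone F3.
  - Perborate converts F3 into the (R)-β-hydroxy ketone F4.
  - PPh3 and DIAD in THF at 0 °C then let the phenol displace the activated carbinol oxygen with inversion. This gives 11 directly, so that only step 7 remains.

**Step 3.**
- What may go wrong: facial selectivity may be poor on this twisted, doubly ortho-substituted aryl enone. Addition to the electron-rich β-aryl terminus may be slow, and retro-aldol cleavage or dehydration may occur during the mildly basic oxidation.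
- Fallback: it sets out from 3 and returns at 7. It sets the carbinol by ketone reduction instead of C–B bond formation.
  - Ketone 3 is deprotonated with LiN(SiMe3)2 (2 equiv, THF, −78 °C) and C-acylated with purchased 4-(benzyloxy)-3-methoxybenzoyl chloride F5 to give the 1,3-diketone F6.
  - Asymmetric transfer hydrogenation with RuCl[(S,S)-TsDPEN](p-cymene) in HCO2H–Et3N should reduce only the unhindered ring B carbonyl. It follows the firmly established correlation of the (S,S)-catalyst with (S)-aryl carbinols and gives 7.

**Step 1.**
- What may go wrong: Lewis acid chelation may remove the methyl ether ortho to the new carbonyl. Acylation may also be slow at a position flanked by bromine and methoxy.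
- Fallback: it sets out from 1 and returns at 3. It reverses the polarity, so that ring A acts as the nucleophile under non-acidic conditions.
  - Arene 1 is iodinated (NIS, cat. CF3CO2H, MeCN) to 1-bromo-2-iodo-3,4,5-trimethoxybenzene F7.
  - Selective iodine–magnesium exchange (iPrMgCl·LiCl, THF, −40 °C) gives (6-bromo-2,3,4-trimethoxyphenyl)magnesium chloride F8.
  - F8 is acetylated with N-methoxy-N-methylacetamide to give 3.

Further compounds
F1 | step 5 | 1-(6-hydroxy-2,3,4-trimethoxyphenyl)ethan-1-one (purchased) | CC(=O)c1c(O)cc(OC)c(OC)c1OC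
F2 | step 5 | (E)-3-[4-(benzyloxy)-3-methoxyphenyl]-1-(6-hydroxy-2,3,4-trimethoxyphenyl)prop-2-en-1-one | COc1cc(/C=C/C(=O)c2c(O)cc(OC)c(OC)c2OC)ccc1OCc1ccccc1
F3 | step 5 | (3R)-3-[4-(benzyloxy)-3-methoxyphenyl]-1-(6-hydroxy-2,3,4-trimethoxyphenyl)-3-(4,4,5,5-tetramethyl-1,3,2-dioxaborolan-2-yl)propan-1-one | COc1cc([C@H](B2OC(C)(C)C(C)(C)O2)CC(=O)c2c(O)cc(OC)c(OC)c2OC)ccc1OCc1ccccc1
F4 | step 5 | (3R)-3-[4-(benzyloxy)-3-methoxyphenyl]-3-hydroxy-1-(6-hydroxy-2,3,4-trimethoxyphenyl)propan-1-one | COc1cc([C@H](O)CC(=O)c2c(O)cc(OC)c(OC)c2OC)ccc1OCc1ccccc1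
F5 | step 3 | 4-(benzyloxy)-3-methoxybenzoyl chloride (purchased) | COc1cc(C(=O)Cl)ccc1OCc1ccccc1
F6 | step 3 | 1-[4-(benzyloxy)-3-methoxyphenyl]-3-(6-bromo-2,3,4-trimethoxyphenyl)propane-1,3-dione | COc1cc(C(=O)CC(=O)c2c(Br)cc(OC)c(OC)c2OC)ccc1OCc1ccccc1
F7 | step 1 | 1-bromo-2-iodo-3,4,5-trimethoxybenzene | COc1cc(Br)c(I)c(OC)c1OC
F8 | step 1 | (6-bromo-2,3,4-trimethoxyphenyl)magnesium chloride | COc1cc(Br)c([Mg]Cl)c(OC)c1OC
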